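You asked how much of the electrophile will have reacted after 2.0 d in delta, gamma and epsilon, and your hunch is that more nucleophile simply carries it further. We agree on the direction; a balance of the nucleophile sizes the product, and the reacted electrophile beyond that goes to the protic impurity.

| setting | winter | delta | gamma | epsilon |
|---|---|---|---|---|
| electrophile | 0.085 M | 0.085 M | 0.085 M | 0.085 M |
| nucleophile | 0.053 M | 0.0850 M | 0.130 M | 0.190 M |
| protic impurity | 0.0425 M | 0.0425 M | 0.0425 M | 0.0425 M |
| remark | run made earlier |  |  |  |
| time |  | 2.0 d | 2.0 d | 2.0 d |

- winter (time / h: electrophile / %, product / %): 4.00: 61.3, 30.1; 6.00: 57.2, 31.0; 10.0: 52.4, 31.3; 20.0: 43.0, 31.9; 30.0: 36.9, 31.3; 50.0: 29.7, 31.0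

(readings scatter by 0.5 percentage points)

- reactions considered so far: electrophile + nucleophile <-> acid set free + product; nucleophile + acid set free <-> protonated nucleophile; electrophile + protic impurity -> quenched substrate

1. part of the electrophile that has reacted at the end, delta
2. part of the electrophile that has reacted at the end, gamma
3. part of the electrophile that has reacted at the end, epsilon
4. what raising the concentration of nucleophile from its lowest to its highest value here does to the part of the electrophile that has reacted (changes below 5 percentage points count as none) (it falls / it rises / no change)

In the winter run the product readings stay between 30.1% and 31.9% from 4.00 h on, with a scatter of 0.5 percentage points, while the electrophile readings keep falling, from 61.3% to 29.7% at 50.0 h. So write the balance of the nucleophile: each product takes one, and the acid set free takes a second as protonated nucleophile. The winter charge then allows 31.2% of the electrophile charge as product, which is where the readings sit. We call this the product ceiling: the nucleophile charge divided by two, as a fraction of the electrophile charge.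

The electrophile charge stays as in the winter run, so we scale the ceiling with the nucleophile charge: it is 50.0% for delta and 76.5% for gamma, with nucleophile as the limiting reagent. For epsilon it is 112%, above the whole charge, so there electrophile becomes the limiting one. We take these ceilings as floors for delta and gamma, and the protic impurity then drains the electrophile left above them.

The forecast, resting on “each product uses two nucleophiles, one reacting and one taking up the acid”, gives 82% (78% to 86%) for delta, 95% (90% to 98.5%) for gamma and 99.5% (97% to 100%) for epsilon, with the trend: it rises.

The flasks give 81.3% for delta, 93.8% for gamma and >99.9% for epsilon, so the trend is it rises, by 19 points.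

    electrophile + nucleophile ⇌ acid set free + product (K = 1.80, k = 7.90 M⁻¹ h⁻¹)
    nucleophile + acid set free ⇌ protonated nucleophile, settled at all times (K = 1.10 × 10⁵ M⁻¹)
    electrophile + protic impurity → quenched substrate (k = 0.810 M⁻¹ h⁻¹)

The rise is owed to the nucleophile charge: with the difference in that charge taken away, so that epsilon holds delta's nucleophile, 81.3% of the electrophile reacts rather than >99.9%. At the asked time product stands at 49.9% in delta against a ceiling of 50.0%, and at 75.6% in gamma against 76.5%. In one more flask, like gamma but with 0.21 M of electrophile, the ceiling comes to 31.0%, and after 2.00 d product stands at 31.1%, with 48.9% of the electrophile still there.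

The numbers in the tables were computed for substances that don't exist, and the scatter is random.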